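Numbering: the C17 chain runs from C1 (the CH3 on the C–Cl carbon) through C4 (C=O) to C17, which sits on C3' of the furan ring. Retrosynthetic cuts, in order: O–Si at C3 (helper), C5–C6, C12–C13, C11=C12, C6–C7, C4–C5, C14–CH3, C17–C3'.
Enabling feature: C5 is a bare CH2 between the C4 carbonyl and the methyl-bearing C6–H. C5 can therefore enter as the diazo carbon of a C1–C5 α-diazo ketone, and C6 as the only carbon ligand on a boron atom. A 1,2-shift from B to C5 with loss of N2 joins the halves without base or metal carbene, which the C2–Cl/C3–O pair, the C11–C14 diene and the furan ring (O1', C2'–C5') would not tolerate.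
Forward: (a) C3'–C17 by Negishi coupling, then C14–CH3 by carboalumination, to the alkenyl iodide. (b) Citronellene to the C7 boronate, then C6–C7 (lithiation–borylation), C11=C12 (cross-metathesis), C12–C13 (Suzuki–Miyaura) and the trifluoroborate. (c) Threonine to the chlorohydrin acid, then C4–C5 by acylation of diazomethane. Union at C5–C6 and desilylation follow; the furan is bought and no ring is built.
Stereochemistry: C10 comes from (R)-β-citronellene. C6 comes from (−)-sparteine-controlled lithiation and is carried through the union with retention. C2 and C3 come from L-threonine by way of the cis-epoxide (net inversion at both carbons). 13E comes from syn-carboalumination and 11E from metathesis.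
Helpers and their removal: boron at C6 (Bpin → BF3K → BF2) leaves as boric acid, N2 at C5 leaves as gas, and the silyl group on O3 leaves in the last step.

Key step: step 16

Assumption: the R enantiomer of β-citronellene, (−)-sparteine and ethyl 2,4,6-triisopropylbenzoate are taken as catalogue chemicals, and the enantiomeric purity of the terpene sets that of C10.

Step 1
Reactants: 1 (5-iodopent-1-yn-1-yl)trimethylsilane; 2 3-bromofuran
Product: 4 [5-(furan-3-yl)pent-1-yn-1-yl]trimethylsilane, via alkylzinc iodide 3 (not isolated)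
Conditions: Zn dust, LiCl, THF, 25 → 40 °C; then 2, Pd(OAc)2 (cat.), SPhos (cat.), THF, 25 → 50 °C
Reagents that add atoms: zinc, [Zn] (kept only in 3)
Why: Direct zinc insertion into the primary iodide and Negishi sp3–sp2 coupling at the C–Br bond of 2 should fix the 3-substitution of the furan ring without the labile 3-lithiofuran, while the silyl cap keeps the alkyne out of the palladium cycle.

Step 2
Reactants: 4 [5-(furan-3-yl)pent-1-yn-1-yl]trimethylsilane
Product: 5 3-(pent-4-yn-1-yl)furan
Conditions: K2CO3 (cat.), MeOH, rt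
Reagents that add atoms: none
Why: Carbonate-catalysed methanolysis of the alkynyl C–Si bond (protodesilylation) touches nothing else in 4.

Step 3
Reactants: 5 3-(pent-4-yn-1-yl)furan
Product: 7 3-[(4E)-5-iodo-4-methylpent-4-en-1-yl]furan, via alkenylalane 6 (not isolated)
Conditions: Me3Al, Cp2ZrCl2 (cat.), CH2Cl2, 0 °C → rt; then I2, THF, −30 → 0 °C
Reagents that add atoms: trimethylaluminium, C[Al](C)C; iodine, II
Why: Zirconium-catalysed Negishi carboalumination adds CH3 and Al syn across the terminal alkyne with Al at the terminus, and iodinolysis with retention should therefore give the E trisubstituted alkenyl iodide (later 13E).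

Step 4
Reactants: 8 (3R)-3,7-dimethylocta-1,6-diene ((R)-β-citronellene)
Product: 9 (4R)-4-methylhex-5-en-1-ol
Conditions: O3 (one equivalent, Sudan Red 7B end point), CH2Cl2/MeOH, −78 °C; then NaBH4, −78 °C → rt
Reagents that add atoms: ozone, [O-][O+]=O
Why: In this ozonolysis with reductive work-up the electrophilic ozone should attack the electron-rich trisubstituted alkene well before the vinyl group, and the stereocentre of the chiral pool (later C10) is not involved.

Step 5
Reactants: 9 (4R)-4-methylhex-5-en-1-ol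
Product: 10 (3R)-6-iodo-3-methylhex-1-ene
Conditions: I2, PPh3, imidazole, CH2Cl2, 0 °C → rt
Reagents that add atoms: iodine, II
Why: Appel-type iodination replaces the primary hydroxyl by SN2 attack of iodide on the alkoxyphosphonium salt under nearly neutral conditions that leave the vinyl group and the stereocentre alone.

Step 6
Reactants: 10 (3R)-6-iodo-3-methylhex-1-ene
Product: 12 4,4,5,5-tetramethyl-2-[(4R)-4-methylhex-5-en-1-yl]-1,3,2-dioxaborolane, via alkyllithium 11 (not isolated)
Conditions: t-BuLi (2 equiv), Et2O/pentane, −78 °C; then i-PrOBpin, −78 °C → rt; H2O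
Reagents that add atoms: 2-isopropoxy-4,4,5,5-tetramethyl-1,3,2-dioxaborolane, CC(C)OB1OC(C)(C)C(C)(C)O1; tert-butyllithium, [Li]C(C)(C)C (lithium kept only in 11)
Why: Lithium–iodine exchange followed by trapping with a borate ester is a two-electron route to the primary boronate, and at −78 °C the 5-exo carbolithiation of the hexenyllithium 11 is too slow to compete.

Step 7
Reactants: 12 4,4,5,5-tetramethyl-2-[(4R)-4-methylhex-5-en-1-yl]-1,3,2-dioxaborolane; 13 ethyl 2,4,6-triisopropylbenzoate
Product: 16 4,4,5,5-tetramethyl-2-[(2R,6R)-6-methyloct-7-en-2-yl]-1,3,2-dioxaborolane, via lithiated benzoate 14 (not isolated), via boronate complex 15 (not isolated)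
Conditions: 13, s-BuLi, (−)-sparteine, Et2O, −78 °C; then 12, −78 °C; then 35 °C
Reagents that add atoms: sec-butyllithium, [Li]C(C)CC (lithium kept only in 14 and 15)
Why: Sparteine-mediated asymmetric lithiation–borylation: s-BuLi/(−)-sparteine removes the pro-S hydrogen of 13, 12 captures 14 with retention, and the 1,2-metallate shift of 15 displaces the benzoate with inversion, which should set C6 as R under reagent control.

Step 8
Reactants: 16 4,4,5,5-tetramethyl-2-[(2R,6R)-6-methyloct-7-en-2-yl]-1,3,2-dioxaborolane; 17 4,4,5,5-tetramethyl-2-vinyl-1,3,2-dioxaborolane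
Product: 18 2,2'-[(1E,3R,7R)-3-methyloct-1-ene-1,7-diyl]bis(4,4,5,5-tetramethyl-1,3,2-dioxaborolane)
Conditions: second-generation Grubbs catalyst (cat.), CH2Cl2, 40 °C
Reagents that add atoms: none
Why: Olefin cross-metathesis of the vinyl group with vinylboronate 17 should give the E alkenylboronate (later 11E) for steric reasons, and the saturated secondary boronate is inert to the ruthenium carbene.

Step 9
Reactants: 18 2,2'-[(1E,3R,7R)-3-methyloct-1-ene-1,7-diyl]bis(4,4,5,5-tetramethyl-1,3,2-dioxaborolane); 7 3-[(4E)-5-iodo-4-methylpent-4-en-1-yl]furan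
Product: 19 2-[(2R,6R,7E,9E)-13-(furan-3-yl)-6,10-dimethyltrideca-7,9-dien-2-yl]-4,4,5,5-tetramethyl-1,3,2-dioxaborolane
Conditions: PdCl2(dppf) (cat.), Cs2CO3, DMF/H2O, rt → 45 °C
Reagents that add atoms: none
Why: Suzuki–Miyaura coupling with retention of both alkene geometries builds the E,E-diene, and only the sp2 boronate transmetallates under these conditions while the secondary sp3 boronate stays intact.

Step 10
Reactants: 19 2-[(2R,6R,7E,9E)-13-(furan-3-yl)-6,10-dimethyltrideca-7,9-dien-2-yl]-4,4,5,5-tetramethyl-1,3,2-dioxaborolane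
Product: 20 potassium trifluoro[(2R,6R,7E,9E)-13-(furan-3-yl)-6,10-dimethyltrideca-7,9-dien-2-yl]borate
Conditions: KHF2 (aq), MeOH, rt; repeated evaporation from aq MeOH
Reagents that add atoms: potassium hydrogen difluoride, [K+].[F-].F
Why: Ligand exchange with bifluoride turns the unreactive pinacol boronate into a crystalline trifluoroborate without touching the C–B stereocentre, and the medium is mild enough for furan and diene.

Step 11
Reactants: 21 L-threonine
Product: 22 (2S,3R)-2-bromo-3-hydroxybutanoic acid
Conditions: NaNO2, KBr, aq H2SO4, 0 °C → rt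
Reagents that add atoms: potassium bromide, [K+].[Br-]
Why: Diazotisation with halide capture proceeds by double inversion through the α-lactone, so bromide should replace nitrogen with net retention at C2 of the acid.

Step 12
Reactants: 22 (2S,3R)-2-bromo-3-hydroxybutanoic acid
Product: 23 potassium (2R,3R)-3-methyloxirane-2-carboxylate (cis)
Conditions: KOH (2 equiv), EtOH, 0 °C → rt
Reagents that add atoms: potassium hydroxide, [K+].[OH-]
Why: Intramolecular Williamson closure of the halohydrin: the C3 alkoxide displaces bromide from the rear, which inverts C2 and should give the cis-epoxide as its potassium salt.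

Step 13
Reactants: 23 potassium (2R,3R)-3-methyloxirane-2-carboxylate
Product: 24 (2S,3S)-3-chloro-2-hydroxybutanoic acid
Conditions: HCl (4 M in 1,4-dioxane), Et2O, −20 °C → rt
Reagents that add atoms: hydrogen chloride, Cl
Why: Acid-promoted SN2 opening of the protonated oxirane: the carboxyl group disfavours positive charge at C2, so chloride should attack C3 from the rear, which inverts C3, leaves the C2–O bond untouched and turns the cis-epoxide into the syn chlorohydrin.

Step 14
Reactants: 24 (2S,3S)-3-chloro-2-hydroxybutanoic acid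
Product: 25 tert-butyldimethylsilyl (2S,3S)-2-[(tert-butyldimethylsilyl)oxy]-3-chlorobutanoate
Conditions: TBSCl, imidazole, DMF, rt
Reagents that add atoms: tert-butyldimethylsilyl chloride, CC(C)(C)[Si](C)(C)Cl
Why: Standard imidazole-promoted silylation caps both the hydroxyl and the carboxyl group, and the weak base cannot close the chlorohydrin back to the epoxide.

Step 15
Reactants: 25 tert-butyldimethylsilyl (2S,3S)-2-[(tert-butyldimethylsilyl)oxy]-3-chlorobutanoate
Product: 27 (3S,4S)-3-[(tert-butyldimethylsilyl)oxy]-4-chloro-1-diazopentan-2-one, via acid chloride 26 (not isolated)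
Conditions: (COCl)2, DMF (cat.), CH2Cl2, 0 °C → rt; evaporate; then CH2N2 (excess), Et2O, 0 °C
Reagents that add atoms: diazomethane, C=[N+]=[N-]; oxalyl chloride, O=C(Cl)C(=O)Cl (chlorine kept only in 26)
Why: The silyl ester is converted by the chloroiminium salt into the acid chloride under neutral conditions that spare the silyl ether, and acylation of diazomethane (first stage of the Arndt–Eistert sequence) then installs C5 as a diazo carbon with the second equivalent taking up HCl.

Step 16
Reactants: 20 potassium trifluoro[(2R,6R,7E,9E)-13-(furan-3-yl)-6,10-dimethyltrideca-7,9-dien-2-yl]borate; 27 (3S,4S)-3-[(tert-butyldimethylsilyl)oxy]-4-chloro-1-diazopentan-2-one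
Product: 30 (2S,3S,6R,10R,11E,13E)-3-[(tert-butyldimethylsilyl)oxy]-2-chloro-17-(furan-3-yl)-6,10,14-trimethylheptadeca-11,13-dien-4-one, via difluoroborane 28 (not isolated), via boron enolate 29 (not isolated)
Conditions: Me3SiCl, 2,6-di-tert-butyl-4-methylpyridine (cat.), MeCN/CH2Cl2, 0 °C; then 27, −78 → 0 °C; then H2O/MeOH
Reagents that add atoms: none
Why: Proposed new method: Me3SiCl strips one fluoride from 20 to give the three-coordinate difluoroborane 28, whose empty p orbital is attacked by the nucleophilic diazo carbon (future C5) of 27; the α-diazonio borate then expels N2 while the only carbon ligand on boron, the secondary C6 alkyl group, shifts from B to C5, and the α-boryl ketone relaxes by a 1,3-boron shift to the O-boron enolate 29, which water protonates at C5. The closest known reaction types are the Hooz reaction of trialkylboranes with α-diazo ketones, the homologation of alkyldifluoroboranes made in the same way with stabilised diazoalkanes, and the amination of enantioenriched secondary alkyldihaloboranes with azides, all of which run through the same 1,2-metallate shift; what is new is the union of an enantioenriched secondary alkyldifluoroborane with a functionalised α-diazo ketone. No ring is closed and no new stereocentre is made: C6 is carried over with retention because the migrating carbon keeps its bonding face during the shift, and C5 ends as CH2. Group selectivity is secured by the substrate, since fluoride does not migrate and 29 has no B–C bond left for a second insertion. Chemoselectivity is secured by the absence of a metal carbene and of base: the furan ring and the C11–C14 diene are not cyclopropanated, and the enolate arises only on the C5 side of C4, so C3–H is never removed and neither epimerisation at C3 nor loss of chloride from C2 can start. The hindered pyridine takes up adventitious acid without binding boron, so that furan and diene are not protonated.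

Step 17
Reactants: 30 (2S,3S,6R,10R,11E,13E)-3-[(tert-butyldimethylsilyl)oxy]-2-chloro-17-(furan-3-yl)-6,10,14-trimethylheptadeca-11,13-dien-4-one
Product: 31 (2S,3S,6R,10R,11E,13E)-2-chloro-17-(furan-3-yl)-3-hydroxy-6,10,14-trimethylheptadeca-11,13-dien-4-one (CNP0261264.1)
Conditions: HF·pyridine, pyridine, THF, 0 °C → rt
Reagents that add atoms: none
Why: Fluoride-driven desilylation in a pyridine-buffered medium frees the C3 hydroxyl without the base that would trigger epoxide closure or loss of HCl and without acid strong enough to harm furan or diene.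

Compound list
1 | (5-iodopent-1-yn-1-yl)trimethylsilane | C[Si](C)(C)C#CCCCI | starting material
2 | 3-bromofuran | Brc1ccoc1 | starting material
3 | [5-(trimethylsilyl)pent-4-yn-1-yl]zinc iodide | C[Si](C)(C)C#CCCC[Zn]I | intermediate
4 | [5-(furan-3-yl)pent-1-yn-1-yl]trimethylsilane | C[Si](C)(C)C#CCCCc1ccoc1 | intermediate
5 | 3-(pent-4-yn-1-yl)furan | C#CCCCc1ccoc1 | intermediate
6 | [(1E)-5-(furan-3-yl)-2-methylpent-1-en-1-yl]dimethylaluminium | C/C(=C\[Al](C)C)CCCc1ccoc1 | intermediate
7 | 3-[(4E)-5-iodo-4-methylpent-4-en-1-yl]furan | C/C(=C\I)CCCc1ccoc1 | intermediate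
8 | (3R)-3,7-dimethylocta-1,6-diene ((R)-β-citronellene) | C=C[C@H](C)CCC=C(C)C | starting material
9 | (4R)-4-methylhex-5-en-1-ol | C=C[C@H](C)CCCO | intermediate
10 | (3R)-6-iodo-3-methylhex-1-ene | C=C[C@H](C)CCCI | intermediate
11 | [(4R)-4-methylhex-5-en-1-yl]lithium | C=C[C@H](C)CCC[Li] | intermediate
12 | 4,4,5,5-tetramethyl-2-[(4R)-4-methylhex-5-en-1-yl]-1,3,2-dioxaborolane | C=C[C@H](C)CCCB1OC(C)(C)C(C)(C)O1 | intermediate
13 | ethyl 2,4,6-triisopropylbenzoate | CCOC(=O)c1c(C(C)C)cc(C(C)C)cc1C(C)C | starting material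
14 | (1S)-1-lithioethyl 2,4,6-triisopropylbenzoate (sparteine complex, ligand not drawn) | C[C@H]([Li])OC(=O)c1c(C(C)C)cc(C(C)C)cc1C(C)C | intermediate
15 | lithium boronate complex of 12 and 14 (B in place of Li, retention) | [Li+].C[C@H]([B-]1(CCC[C@@H](C)C=C)OC(C)(C)C(C)(C)O1)OC(=O)c2c(C(C)C)cc(C(C)C)cc2C(C)C | intermediate
16 | 4,4,5,5-tetramethyl-2-[(2R,6R)-6-methyloct-7-en-2-yl]-1,3,2-dioxaborolane | C=C[C@H](C)CCC[C@@H](C)B1OC(C)(C)C(C)(C)O1 | intermediate
17 | 4,4,5,5-tetramethyl-2-vinyl-1,3,2-dioxaborolane | C=CB1OC(C)(C)C(C)(C)O1 | starting material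
18 | 2,2'-[(1E,3R,7R)-3-methyloct-1-ene-1,7-diyl]bis(4,4,5,5-tetramethyl-1,3,2-dioxaborolane) | CC1(C)OB(/C=C/[C@H](C)CCC[C@@H](C)B2OC(C)(C)C(C)(C)O2)OC1(C)C | intermediate
19 | 2-[(2R,6R,7E,9E)-13-(furan-3-yl)-6,10-dimethyltrideca-7,9-dien-2-yl]-4,4,5,5-tetramethyl-1,3,2-dioxaborolane | C/C(=C\C=C\[C@H](C)CCC[C@@H](C)B1OC(C)(C)C(C)(C)O1)CCCc1ccoc1 | intermediate
20 | potassium trifluoro[(2R,6R,7E,9E)-13-(furan-3-yl)-6,10-dimethyltrideca-7,9-dien-2-yl]borate | [K+].C/C(=C\C=C\[C@H](C)CCC[C@@H](C)[B-](F)(F)F)CCCc1ccoc1 | intermediate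
21 | L-threonine, (2S,3R)-2-amino-3-hydroxybutanoic acid | C[C@@H](O)[C@H](N)C(=O)O | starting material
22 | (2S,3R)-2-bromo-3-hydroxybutanoic acid | C[C@@H](O)[C@H](Br)C(=O)O | intermediate
23 | potassium (2R,3R)-3-methyloxirane-2-carboxylate (cis) | [K+].C[C@H]1O[C@H]1C(=O)[O-] | intermediate
24 | (2S,3S)-3-chloro-2-hydroxybutanoic acid | OC(=O)[C@H](O)[C@H](C)Cl | intermediate
25 | tert-butyldimethylsilyl (2S,3S)-2-[(tert-butyldimethylsilyl)oxy]-3-chlorobutanoate | CC(C)(C)[Si](C)(C)OC(=O)[C@H](O[Si](C)(C)C(C)(C)C)[C@H](C)Cl | intermediate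
26 | (2R,3S)-2-[(tert-butyldimethylsilyl)oxy]-3-chlorobutanoyl chloride (same spatial arrangement as 25; the C2 descriptor changes only through the priority of COCl) | ClC(=O)[C@H](O[Si](C)(C)C(C)(C)C)[C@H](C)Cl | intermediate
27 | (3S,4S)-3-[(tert-butyldimethylsilyl)oxy]-4-chloro-1-diazopentan-2-one | [N-]=[N+]=CC(=O)[C@H](O[Si](C)(C)C(C)(C)C)[C@H](C)Cl | intermediate
28 | difluoro[(2R,6R,7E,9E)-13-(furan-3-yl)-6,10-dimethyltrideca-7,9-dien-2-yl]borane | C/C(=C\C=C\[C@H](C)CCC[C@@H](C)B(F)F)CCCc1ccoc1 | intermediate
29 | difluoroboron enolate of 30 (C4–O–BF2, C4=C5, geometry open) | C/C(=C\C=C\[C@H](C)CCC[C@@H](C)C=C(OB(F)F)[C@H](O[Si](C)(C)C(C)(C)C)[C@H](C)Cl)CCCc1ccoc1 | intermediate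
30 | (2S,3S,6R,10R,11E,13E)-3-[(tert-butyldimethylsilyl)oxy]-2-chloro-17-(furan-3-yl)-6,10,14-trimethylheptadeca-11,13-dien-4-one | C/C(=C\C=C\[C@H](C)CCC[C@@H](C)CC(=O)[C@H](O[Si](C)(C)C(C)(C)C)[C@H](C)Cl)CCCc1ccoc1 | intermediate
31 | (2S,3S,6R,10R,11E,13E)-2-chloro-17-(furan-3-yl)-3-hydroxy-6,10,14-trimethylheptadeca-11,13-dien-4-one | C/C(=C\C=C\[C@H](C)CCC[C@@H](C)CC(=O)[C@H](O)[C@H](C)Cl)CCCc1ccoc1 | target

Total step count: 17. Longest linear sequence: 9 steps (steps 4–10, 16, 17).

Steps most likely to fail

Step 16 (the labelled step).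
- Risk: capture of the difluoroborane by the acceptor-substituted diazo carbon may be slow. Acid-induced decay of the diazo ketone, or protonation of furan and diene, could then overtake the 1,2-shift.
- Fallback: known chemistry, from 19 back to 30.
- Matteson homologation of 19 (BrCH2Cl, n-BuLi, THF, −78 °C → rt) inserts C5 with retention at C6. It gives the primary boronate 2-[(2S,6R,7E,9E)-13-(furan-3-yl)-2,6,10-trimethyltrideca-7,9-dien-1-yl]-4,4,5,5-tetramethyl-1,3,2-dioxaborolane F1.
- Oxidation (H2O2, aq NaOH, THF, 0 °C) gives (2R,6R,7E,9E)-13-(furan-3-yl)-2,6,10-trimethyltrideca-7,9-dien-1-ol F2.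
- Appel iodination (I2, PPh3, imidazole) gives 3-[(4E,6E,8R,12R)-13-iodo-4,8,12-trimethyltrideca-4,6-dien-1-yl]furan F3.
- Zinc insertion (Zn, LiCl, THF) gives [(2R,6R,7E,9E)-13-(furan-3-yl)-2,6,10-trimethyltrideca-7,9-dien-1-yl]zinc iodide F4.
- Negishi acylation of F4 with acid chloride 26 (first stage of step 15; Pd(PPh3)4 cat., THF, 0 °C → rt) gives 30.

Step 13.
- Risk: poor regioselectivity. Chloride may attack the oxirane carbon next to the carboxyl group, or adventitious water may open the ring.
- Fallback: from 23 back to 24. The oxidation level is lowered so that a titanium chelate directs the opening.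
- Ethyl chloroformate (THF, 0 °C) converts 23 into the mixed anhydride ethoxycarbonyl (2R,3R)-3-methyloxirane-2-carboxylate F5.
- NaBH4 (aq THF) reduces F5 to [(2S,3R)-3-methyloxiran-2-yl]methanol F6.
- Ti(OiPr)4 with diethylammonium chloride (CH2Cl2, rt) binds the alkoxide and the epoxide oxygen and delivers chloride to the distal carbon with inversion. This gives (2S,3S)-3-chlorobutane-1,2-diol F7.
- TEMPO (cat.), NaOCl (cat.) and NaClO2 (MeCN, pH 6.8 buffer) oxidise only the primary alcohol of F7 and give 24.

Step 8.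
- Risk: metathesis at the α-branched vinyl group may be sluggish. Decay of the ruthenium carbene to hydrides could then move the double bond and erode C10.
- Fallback: from 16 back to 19. It replaces steps 8 and 9 and the iodinolysis of step 3.
- Ozonolysis of 16 (O3, CH2Cl2, −78 °C; PPh3) gives (2R,6R)-2-methyl-6-(4,4,5,5-tetramethyl-1,3,2-dioxaborolan-2-yl)heptanal F8.
- Takai olefination (CrCl2, CHI3, THF, 0 °C) gives 2-[(2R,6R,7E)-8-iodo-6-methyloct-7-en-2-yl]-4,4,5,5-tetramethyl-1,3,2-dioxaborolane F9.
- Alkenylalane 6 is made from 5 as in step 3 and freed from excess Me3Al under reduced pressure. Coupling it with F9 (Pd(PPh3)4 cat., ZnCl2 cat., THF, rt) gives 19.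

Further compounds
F1 | step 16 | 2-[(2S,6R,7E,9E)-13-(furan-3-yl)-2,6,10-trimethyltrideca-7,9-dien-1-yl]-4,4,5,5-tetramethyl-1,3,2-dioxaborolane | C/C(=C\C=C\[C@H](C)CCC[C@@H](C)CB1OC(C)(C)C(C)(C)O1)CCCc1ccoc1
F2 | step 16 | (2R,6R,7E,9E)-13-(furan-3-yl)-2,6,10-trimethyltrideca-7,9-dien-1-ol | C/C(=C\C=C\[C@H](C)CCC[C@@H](C)CO)CCCc1ccoc1
F3 | step 16 | 3-[(4E,6E,8R,12R)-13-iodo-4,8,12-trimethyltrideca-4,6-dien-1-yl]furan | C/C(=C\C=C\[C@H](C)CCC[C@@H](C)CI)CCCc1ccoc1
F4 | step 16 | [(2R,6R,7E,9E)-13-(furan-3-yl)-2,6,10-trimethyltrideca-7,9-dien-1-yl]zinc iodide | C/C(=C\C=C\[C@H](C)CCC[C@@H](C)C[Zn]I)CCCc1ccoc1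
F5 | step 13 | ethoxycarbonyl (2R,3R)-3-methyloxirane-2-carboxylate (mixed anhydride) | C[C@H]1O[C@H]1C(=O)OC(=O)OCC
F6 | step 13 | [(2S,3R)-3-methyloxiran-2-yl]methanol | C[C@H]1O[C@H]1CO
F7 | step 13 | (2S,3S)-3-chlorobutane-1,2-diol | OC[C@H](O)[C@H](C)Cl
F8 | step 8 | (2R,6R)-2-methyl-6-(4,4,5,5-tetramethyl-1,3,2-dioxaborolan-2-yl)heptanal | O=C[C@H](C)CCC[C@@H](C)B1OC(C)(C)C(C)(C)O1
F9 | step 8 | 2-[(2R,6R,7E)-8-iodo-6-methyloct-7-en-2-yl]-4,4,5,5-tetramethyl-1,3,2-dioxaborolane | I/C=C/[C@H](C)CCC[C@@H](C)B1OC(C)(C)C(C)(C)O1
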